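**Strategy.** The chroman is cut at C2–C3 and at O1–C8a. The benzene ring is carried as a dearomatised quinone bisketal: because O1–C8a and the C6 hydroxyl are para to each other, C8a can be a ketal carbon that accepts the tertiary oxygen, and no phenol protection is needed. In the key step a lithiated (2R)-methylcarbinol benzoate holding the whole side chain captures the 2-(cyclohexadienyl)ethyl boronic ester; a stereospecific 1,2-metallate shift makes C2–C3 and the quaternary C2 centre, oxidation gives the tertiary alkoxide, and acid closes the pyran ring at C8a. Reduction then aromatises the carbocycle. The chain comes from (R)-citronellyl bromide and (R)-3-bromo-2-methylpropan-1-ol.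

Key step: step 13

Remark: 1, 2, 6 and 16 are taken as purchased; 26 is expected as a mixture of C8a epimers, which is immaterial because C8a becomes aromatic in step 14.

Step 1
Reactants: 1 (2R)-3-bromo-2-methylpropan-1-ol; 2 2-(2-bromoethyl)-2-methyl-1,3-dioxolane
Product: 4 (2S)-2-methyl-5-(2-methyl-1,3-dioxolan-2-yl)pentan-1-ol, via Grignard reagent 3 (not isolated)
Conditions: 2, Mg, THF, 25 °C; 1, MeMgCl (1 equiv), THF, −40 °C; then 3, Li2CuCl4 (cat.), −40 → 25 °C
Reagents that add atoms: none
Why: Copper-catalysed Grignard cross-coupling at the primary bromide of the magnesium alkoxide of 1 should attach the masked acetonyl unit, the methyl-bearing centre being untouched (the descriptor changes only through the priority rules).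

Step 2
Reactants: 4 (2S)-2-methyl-5-(2-methyl-1,3-dioxolan-2-yl)pentan-1-ol
Product: 5 (2S)-2-methyl-5-(2-methyl-1,3-dioxolan-2-yl)pentyl 4-methylbenzenesulfonate
Conditions: TsCl, Et3N, DMAP (cat.), CH2Cl2, 0 → 25 °C
Reagents that add atoms: 4-methylbenzenesulfonyl chloride, Cc1ccc(cc1)S(Cl)(=O)=O
Why: Sulfonylation of the primary alcohol should give the leaving group for the next coupling without touching the stereocentre.

Step 3
Reactants: 5 (2S)-2-methyl-5-(2-methyl-1,3-dioxolan-2-yl)pentyl 4-methylbenzenesulfonate; 6 (6R)-8-bromo-2,6-dimethyloct-2-ene ((R)-citronellyl bromide)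
Product: 8 2-methyl-2-[(4R,8S)-4,8,12-trimethyltridec-11-en-1-yl]-1,3-dioxolane, via citronellylmagnesium bromide 7 (not isolated)
Conditions: 6, Mg, THF; 5, Li2CuCl4 (cat.), THF, −78 → 25 °C
Reagents that add atoms: none
Why: Li2CuCl4-catalysed Grignard–tosylate cross-coupling should join the two chiral-pool units at carbons remote from both methyl-bearing centres, which therefore keep the configurations of 1 and 6.

Step 4
Reactants: 8 2-methyl-2-[(4R,8S)-4,8,12-trimethyltridec-11-en-1-yl]-1,3-dioxolane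
Product: 10 (4S,8R)-4,8-dimethyl-11-(2-methyl-1,3-dioxolan-2-yl)undecan-1-ol, via aldehyde 9 (not isolated)
Conditions: O3, CH2Cl2/MeOH, NaHCO3, −78 °C; then NaBH4, −78 → 25 °C
Reagents that add atoms: ozone, [O-][O+]=O
Why: Ozonolysis of the only alkene with reductive NaBH4 work-up should give the primary alcohol while the buffered medium preserves the ketal.

Step 5
Reactants: 10 (4S,8R)-4,8-dimethyl-11-(2-methyl-1,3-dioxolan-2-yl)undecan-1-ol
Product: 11 2-[(4R,8S)-11-iodo-4,8-dimethylundecyl]-2-methyl-1,3-dioxolane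
Conditions: I2, PPh3, imidazole, CH2Cl2, 0 → 25 °C
Reagents that add atoms: iodine, II
Why: Appel-type iodination of the primary alcohol under imidazole buffering should leave the acid-labile ketal intact.

Step 6
Reactants: 11 2-[(4R,8S)-11-iodo-4,8-dimethylundecyl]-2-methyl-1,3-dioxolane
Product: 13 (6R,10S)-6,10,14-trimethylpentadec-14-en-2-one, via ketal 12 (not isolated)
Conditions: CH2=C(CH3)MgBr, CuI (cat.), THF, −20 → 25 °C; then 2 M HCl (aq), 25 °C
Reagents that add atoms: isopropenylmagnesium bromide, CC(=C)[Mg]Br; water, O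
Why: CuI-catalysed coupling of the alkenyl Grignard reagent with the primary iodide should install the isopropenyl end, and the acidic work-up hydrolyses the dioxolane to the methyl ketone under conditions too mild to hydrate or shift the 1,1-disubstituted alkene.

Step 7
Reactants: 13 (6R,10S)-6,10,14-trimethylpentadec-14-en-2-one
Product: 14 (2S,6R,10S)-6,10,14-trimethylpentadec-14-en-2-ol
Conditions: alcohol dehydrogenase ADH-A (Rhodococcus ruber), NADH (cat.), i-PrOH, phosphate buffer pH 7.5, 30 °C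
Reagents that add atoms: none
Why: Enzymatic ketone reduction, in which the dehydrogenase transfers hydride from NADH to the Re face of methyl ketones, should set the (2S) carbinol centre, with propan-2-ol recycling the cofactor.

Step 8
Reactants: 14 (2S,6R,10S)-6,10,14-trimethylpentadec-14-en-2-ol
Product: 15 (2R,6R,10S)-6,10,14-trimethylpentadec-14-en-2-yl 2,4,6-tri(propan-2-yl)benzoate
Conditions: 2,4,6-triisopropylbenzoic acid, PPh3, DIAD, THF, 0 → 25 °C
Reagents that add atoms: 2,4,6-tri(propan-2-yl)benzoic acid, CC(C)c1cc(C(C)C)c(C(O)=O)c(C(C)C)c1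
Why: Mitsunobu esterification, in which the carboxylate displaces the oxyphosphonium group by SN2 with inversion, should give the (2R) hindered benzoate that directs α-lithiation.

Step 9
Reactants: 16 1,4-dimethoxy-2,3,5-trimethylbenzene
Product: 18 2-(2,5-dimethoxy-3,4,6-trimethylphenyl)ethan-1-ol, via aryllithium 17 (not isolated)
Conditions: n-BuLi, TMEDA, Et2O, 0 → 25 °C; then oxirane, −78 → 25 °C
Reagents that add atoms: oxirane, C1CO1
Why: Methoxy-directed ortho-lithiation at the only free ring position followed by epoxide opening should attach the two-carbon arm that becomes C4 and C3.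

Step 10
Reactants: 18 2-(2,5-dimethoxy-3,4,6-trimethylphenyl)ethan-1-ol
Product: 19 1-(2-bromoethyl)-2,5-dimethoxy-3,4,6-trimethylbenzene
Conditions: CBr4, PPh3, CH2Cl2, 0 °C
Reagents that add atoms: tetrabromomethane, BrC(Br)(Br)Br
Why: Appel bromination should convert the primary alcohol into the bromide needed for borylation.

Step 11
Reactants: 19 1-(2-bromoethyl)-2,5-dimethoxy-3,4,6-trimethylbenzene
Product: 20 1-(2-bromoethyl)-3,3,6,6-tetramethoxy-2,4,5-trimethylcyclohexa-1,4-diene
Conditions: Pt anode, Pt cathode, undivided cell, constant current, MeOH, KOH (1%), 0 °C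
Reagents that add atoms: methanol, CO
Why: Anodic two-electron oxidation of the 1,4-dimethoxyarene with capture by methanol at both oxygen-bearing carbons (anodic bis-ketalisation of hydroquinone dimethyl ethers) should give the base-stable quinone bisketal, which makes C8a a latent electrophile.

Step 12
Reactants: 20 1-(2-bromoethyl)-3,3,6,6-tetramethoxy-2,4,5-trimethylcyclohexa-1,4-diene
Product: 21 5,5-dimethyl-2-[2-(3,3,6,6-tetramethoxy-2,4,5-trimethylcyclohexa-1,4-dien-1-yl)ethyl]-1,3,2-dioxaborinane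
Conditions: B2neop2, CuI (cat.), PPh3 (cat.), LiOMe, DMF, 25 °C
Reagents that add atoms: 5,5,5',5'-tetramethyl-2,2'-bi(1,3,2-dioxaborinane), CC1(C)COB(OC1)B1OCC(C)(C)CO1
Why: CuI-catalysed borylation of the primary alkyl bromide with the alkoxide-activated diboron reagent should proceed under basic conditions that the bisketal tolerates.

Step 13
Reactants: 15 (2R,6R,10S)-6,10,14-trimethylpentadec-14-en-2-yl 2,4,6-tri(propan-2-yl)benzoate; 21 5,5-dimethyl-2-[2-(3,3,6,6-tetramethoxy-2,4,5-trimethylcyclohexa-1,4-dien-1-yl)ethyl]-1,3,2-dioxaborinane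
Product: 26 (2R)-8a-methoxy-2,5,7,8-tetramethyl-2-[(4R,8S)-4,8,12-trimethyltridec-12-en-1-yl]-3,4-dihydro-2H-chromen-6(8aH)-one (C8a epimers), via lithiated benzoate 22 (not isolated), via boronate complex 23 (not isolated), via tertiary boronic ester 24 (not isolated), via tertiary alcohol 25 (not isolated)
Conditions: 15, s-BuLi, TMEDA, CPME, −60 °C; then 21, −60 → 50 °C; NaOH (aq), H2O2, THF, 0 → 25 °C; Na2S2O3 (aq), extraction; camphorsulfonic acid (cat.), MeOH, H2O (2 equiv), 0 → 25 °C; then HC(OMe)3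
Reagents that add atoms: hydrogen peroxide, OO; water, O; methanol, CO
Why: s-BuLi/TMEDA, directed by the hindered benzoate carbonyl, removes the C2 proton of 15 to give configurationally stable 22, which is borylated with retention to 23; on warming, the 2-(cyclohexadienyl)ethyl group migrates from boron to carbon antiperiplanar to the leaving benzoate (lithiation–borylation with 1,2-metallate rearrangement), forming C2–C3 in 24, and basic peroxide turns C–B into C–O with retention to give 25. Acid then ionises the C8a ketal of the quinone bisketal and the tertiary hydroxyl adds to the oxocarbenium ion (6-exo-trig closure of the pyran ring, acid-catalysed ketal exchange), while the C6 ketal is hydrolysed to the cross-conjugated dienone; the orthoformate removes water so that any ring-opened hydroxy-quinone is returned to the cyclic ketal. The C2 centre is controlled by the (2R) carbinol carbon of 15: retention, retention, inversion and retention amount to replacement of H by C3 with the oxygen site unchanged, hence (2R) in 26, whereas C8a forms without control and disappears in step 14. The step needs deprotonation α to oxygen and not at allylic positions, which the directing carbonyl and −60 °C secure, and ring closure at C8a and not at C6, which the six-membered tether from C2 secures.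

Step 14
Reactants: 26 (2R)-8a-methoxy-2,5,7,8-tetramethyl-2-[(4R,8S)-4,8,12-trimethyltridec-12-en-1-yl]-3,4-dihydro-2H-chromen-6(8aH)-one
Product: 27 (2R)-2,5,7,8-tetramethyl-2-[(4R,8S)-4,8,12-trimethyltridec-12-en-1-yl]-3,4-dihydro-2H-chromen-6-ol
Conditions: L-ascorbic acid, AcOH, MeOH, 25 °C, argon
Reagents that add atoms: none
Why: Acid ionises the C8a methoxy group to the chromanoxylium cation, which ascorbic acid reduces by two electrons (the known reduction of 8a-alkoxy tocopherones to chromanols), so the carbocycle should aromatise with no bond to C2 broken and the (2R) centre kept.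

**Compound list**

1 | (2R)-3-bromo-2-methylpropan-1-ol | OC[C@@H](C)CBr | starting material
2 | 2-(2-bromoethyl)-2-methyl-1,3-dioxolane | CC1(CCBr)OCCO1 | starting material
3 | [2-(2-methyl-1,3-dioxolan-2-yl)ethyl]magnesium bromide | CC1(CC[Mg]Br)OCCO1 | intermediate
4 | (2S)-2-methyl-5-(2-methyl-1,3-dioxolan-2-yl)pentan-1-ol | OC[C@@H](C)CCCC1(C)OCCO1 | intermediate
5 | (2S)-2-methyl-5-(2-methyl-1,3-dioxolan-2-yl)pentyl 4-methylbenzenesulfonate | Cc1ccc(cc1)S(=O)(=O)OC[C@@H](C)CCCC1(C)OCCO1 | intermediate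
6 | (6R)-8-bromo-2,6-dimethyloct-2-ene ((R)-citronellyl bromide) | CC(C)=CCC[C@@H](C)CCBr | starting material
7 | [(3R)-3,7-dimethyloct-6-en-1-yl]magnesium bromide | CC(C)=CCC[C@@H](C)CC[Mg]Br | intermediate
8 | 2-methyl-2-[(4R,8S)-4,8,12-trimethyltridec-11-en-1-yl]-1,3-dioxolane | CC(C)=CCC[C@@H](C)CCC[C@@H](C)CCCC1(C)OCCO1 | intermediate
9 | (4S,8R)-4,8-dimethyl-11-(2-methyl-1,3-dioxolan-2-yl)undecanal | O=CCC[C@@H](C)CCC[C@@H](C)CCCC1(C)OCCO1 | intermediate
10 | (4S,8R)-4,8-dimethyl-11-(2-methyl-1,3-dioxolan-2-yl)undecan-1-ol | OCCC[C@@H](C)CCC[C@@H](C)CCCC1(C)OCCO1 | intermediate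
11 | 2-[(4R,8S)-11-iodo-4,8-dimethylundecyl]-2-methyl-1,3-dioxolane | ICCC[C@@H](C)CCC[C@@H](C)CCCC1(C)OCCO1 | intermediate
12 | 2-methyl-2-[(4R,8S)-4,8,12-trimethyltridec-12-en-1-yl]-1,3-dioxolane | C=C(C)CCC[C@@H](C)CCC[C@@H](C)CCCC1(C)OCCO1 | intermediate
13 | (6R,10S)-6,10,14-trimethylpentadec-14-en-2-one | C=C(C)CCC[C@@H](C)CCC[C@@H](C)CCCC(C)=O | intermediate
14 | (2S,6R,10S)-6,10,14-trimethylpentadec-14-en-2-ol | C=C(C)CCC[C@@H](C)CCC[C@@H](C)CCC[C@H](C)O | intermediate
15 | (2R,6R,10S)-6,10,14-trimethylpentadec-14-en-2-yl 2,4,6-tri(propan-2-yl)benzoate | C=C(C)CCC[C@@H](C)CCC[C@@H](C)CCC[C@@H](C)OC(=O)c1c(C(C)C)cc(C(C)C)cc1C(C)C | intermediate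
16 | 1,4-dimethoxy-2,3,5-trimethylbenzene | COc1cc(C)c(OC)c(C)c1C | starting material
17 | (2,5-dimethoxy-3,4,6-trimethylphenyl)lithium | COc1c([Li])c(C)c(OC)c(C)c1C | intermediate
18 | 2-(2,5-dimethoxy-3,4,6-trimethylphenyl)ethan-1-ol | COc1c(CCO)c(C)c(OC)c(C)c1C | intermediate
19 | 1-(2-bromoethyl)-2,5-dimethoxy-3,4,6-trimethylbenzene | COc1c(CCBr)c(C)c(OC)c(C)c1C | intermediate
20 | 1-(2-bromoethyl)-3,3,6,6-tetramethoxy-2,4,5-trimethylcyclohexa-1,4-diene | COC1(OC)C(CCBr)=C(C)C(OC)(OC)C(C)=C1C | intermediate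
21 | 5,5-dimethyl-2-[2-(3,3,6,6-tetramethoxy-2,4,5-trimethylcyclohexa-1,4-dien-1-yl)ethyl]-1,3,2-dioxaborinane | COC1(OC)C(CCB2OCC(C)(C)CO2)=C(C)C(OC)(OC)C(C)=C1C | intermediate
22 | (2R,6R,10S)-2-lithio-6,10,14-trimethylpentadec-14-en-2-yl 2,4,6-tri(propan-2-yl)benzoate | C=C(C)CCC[C@@H](C)CCC[C@@H](C)CCC[C@@]([Li])(C)OC(=O)c1c(C(C)C)cc(C(C)C)cc1C(C)C | intermediate
23 | lithium boronate complex of 22 and 21 (boron on C2 of the (2R,6R,10S)-benzoate; boron also bears the 2-(cyclohexadienyl)ethyl group and the neopentyl glycolate) | [Li+].C=C(C)CCC[C@@H](C)CCC[C@@H](C)CCC[C@@](C)(OC(=O)c1c(C(C)C)cc(C(C)C)cc1C(C)C)[B-]1(CCC2=C(C)C(OC)(OC)C(C)=C(C)C2(OC)OC)OCC(C)(C)CO1 | intermediate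
24 | 5,5-dimethyl-2-[(3S,7R,11S)-3,7,11,15-tetramethyl-1-(3,3,6,6-tetramethoxy-2,4,5-trimethylcyclohexa-1,4-dien-1-yl)hexadec-15-en-3-yl]-1,3,2-dioxaborinane | C=C(C)CCC[C@@H](C)CCC[C@@H](C)CCC[C@@](C)(B1OCC(C)(C)CO1)CCC1=C(C)C(OC)(OC)C(C)=C(C)C1(OC)OC | intermediate
25 | (3R,7R,11S)-3,7,11,15-tetramethyl-1-(3,3,6,6-tetramethoxy-2,4,5-trimethylcyclohexa-1,4-dien-1-yl)hexadec-15-en-3-ol | C=C(C)CCC[C@@H](C)CCC[C@@H](C)CCC[C@@](C)(O)CCC1=C(C)C(OC)(OC)C(C)=C(C)C1(OC)OC | intermediate
26 | (2R)-8a-methoxy-2,5,7,8-tetramethyl-2-[(4R,8S)-4,8,12-trimethyltridec-12-en-1-yl]-3,4-dihydro-2H-chromen-6(8aH)-one (C8a epimers) | C=C(C)CCC[C@@H](C)CCC[C@@H](C)CCC[C@]1(C)CCC2=C(C)C(=O)C(C)=C(C)C2(OC)O1 | intermediate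
27 | (2R)-2,5,7,8-tetramethyl-2-[(4R,8S)-4,8,12-trimethyltridec-12-en-1-yl]-3,4-dihydro-2H-chromen-6-ol | C=C(C)CCC[C@@H](C)CCC[C@@H](C)CCC[C@]1(C)CCc2c(C)c(O)c(C)c(C)c2O1 | target

**Step count.** Total: 14 steps. Longest linear sequence: 10 steps (steps 1 to 8, then 13 and 14).

**Steps most likely to fail**

1. Step 13. The α-lithiation of the secondary dialkyl benzoate may be incomplete, and borylation and the 1,2-shift may be slow with two hindered partners. In the acid stage, over-hydrolysis may open the ring to the hydroxy-quinone. The fallback sets out from ketone 13 and aryllithium 17 and comes back at 26. Ketone 13 is converted by catalytic asymmetric double methylene transfer with dimethyloxosulfonium methylide (Corey–Chaykovsky epoxidation then ring expansion, LaLi3(binaphthoxide)3 catalyst in the enantiomeric form that leads to the (R)-product, triarylphosphine oxide additive) into (2R)-2-methyl-2-[(4R,8S)-4,8,12-trimethyltridec-12-en-1-yl]oxetane F1. Aryllithium 17 with BF3·OEt2 opens F1 at the unsubstituted CH2–O carbon to give the tertiary alcohol (3R,7R,11S)-1-(2,5-dimethoxy-3,4,6-trimethylphenyl)-3,7,11,15-tetramethylhexadec-15-en-3-ol F2. Oxidative demethylation with (NH4)2Ce(NO3)6 in aqueous MeCN gives the hydroxy-quinone 2-[(3R,7R,11S)-3-hydroxy-3,7,11,15-tetramethylhexadec-15-en-1-yl]-3,5,6-trimethylcyclohexa-2,5-diene-1,4-dione F3. MeOH, HC(OMe)3 and catalytic H2SO4 close F3 to 26.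

2. Step 11. Side-chain (benzylic) methoxylation may compete with ring bis-ketalisation, and the basic electrolyte may eliminate HBr from the bromoethyl arm. The fallback keeps the ring aromatic; it sets out from 19 and comes back at 26. Bromide 19 is borylated under the conditions of step 12 to 2-[2-(2,5-dimethoxy-3,4,6-trimethylphenyl)ethyl]-5,5-dimethyl-1,3,2-dioxaborinane F4. Lithiation–borylation of 15 with F4 and peroxide oxidation (step 13 without the acid stage) should give the tertiary alcohol F2. F2 is oxidised with (NH4)2Ce(NO3)6 to the hydroxy-quinone F3, and acidic methanol with HC(OMe)3 closes F3 to 26.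

3. Step 7. Conversion of the water-insoluble ketone may stall, or enantioselection may be incomplete. The fallback sets out from 13 and comes back at 14 and at 15. NaBH4 reduces 13 to (6R,10S)-6,10,14-trimethylpentadec-14-en-2-ol as both C2 epimers F5. Candida antarctica lipase B with vinyl acetate acylates the (2R) epimer to (2R,6R,10S)-6,10,14-trimethylpentadec-14-en-2-yl acetate F6 and leaves 14, which is separated. K2CO3 in MeOH converts F6 into (2R,6R,10S)-6,10,14-trimethylpentadec-14-en-2-ol F7, and acylation of F7 with 2,4,6-tri(propan-2-yl)benzoyl chloride (retention) gives 15 directly.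

**Further compounds**

F1 | step 13 | (2R)-2-methyl-2-[(4R,8S)-4,8,12-trimethyltridec-12-en-1-yl]oxetane | C=C(C)CCC[C@@H](C)CCC[C@@H](C)CCC[C@]1(C)CCO1
F2 | step 13 | (3R,7R,11S)-1-(2,5-dimethoxy-3,4,6-trimethylphenyl)-3,7,11,15-tetramethylhexadec-15-en-3-ol | C=C(C)CCC[C@@H](C)CCC[C@@H](C)CCC[C@@](C)(O)CCc1c(OC)c(C)c(C)c(OC)c1C
F3 | step 13 | 2-[(3R,7R,11S)-3-hydroxy-3,7,11,15-tetramethylhexadec-15-en-1-yl]-3,5,6-trimethylcyclohexa-2,5-diene-1,4-dione | C=C(C)CCC[C@@H](C)CCC[C@@H](C)CCC[C@@](C)(O)CCC1=C(C)C(=O)C(C)=C(C)C1=O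
F4 | step 11 | 2-[2-(2,5-dimethoxy-3,4,6-trimethylphenyl)ethyl]-5,5-dimethyl-1,3,2-dioxaborinane | COc1c(CCB2OCC(C)(C)CO2)c(C)c(OC)c(C)c1C
F5 | step 7 | (6R,10S)-6,10,14-trimethylpentadec-14-en-2-ol (both C2 epimers) | C=C(C)CCC[C@@H](C)CCC[C@@H](C)CCCC(C)O
F6 | step 7 | (2R,6R,10S)-6,10,14-trimethylpentadec-14-en-2-yl acetate | C=C(C)CCC[C@@H](C)CCC[C@@H](C)CCC[C@@H](C)OC(C)=O
F7 | step 7 | (2R,6R,10S)-6,10,14-trimethylpentadec-14-en-2-ol | C=C(C)CCC[C@@H](C)CCC[C@@H](C)CCC[C@@H](C)O
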